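**Retrosynthetic overview**

- The strategy rests on the γ-lactone ring (O1, C2 carbonyl, C3 exo-methylene carbon, C4 bearing CO2H, C5 bearing the 14-oxopentadecyl chain): the unit C2(=O)–C3(=CH2), next to the epimerisable C4–H, is a terminal alkyne plus one molecule of CO.
- O1–C2 and C2–C3 are cut together: palladium cyclocarbonylation of a syn homopropargylic alcohol closes the only ring, with the C4 carboxyl carried as CH2OTBDPS; desilylation and Jones oxidation follow.
- The C4–C5 bond and both stereocentres come from a BF3-promoted SE2' addition of an axially chiral allenylstannane to 15-oxohexadecanal.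
- The stannane is made from (silyloxy)acetaldehyde and TMS-acetylene (ynone, asymmetric transfer hydrogenation, mesylate, anti SN2' stannylation); the keto-aldehyde from ω-pentadecalactone (Weinreb amide, MeMgBr, oxidation).

Key step: step 11

Assumption: in step 3 the alkynyl group is taken to occupy the place of the aryl group in the usual model of the transfer hydrogenation; should the other face be preferred, the (R,R) complex would be used and nothing else would change.

**Route**

Step 1
Reactants: 1 ethynyltrimethylsilane; 2 (tert-butyldiphenylsilyloxy)acetaldehyde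
Product: 4 rac-1-(tert-butyldiphenylsilyloxy)-4-(trimethylsilyl)but-3-yn-2-ol, via lithium (trimethylsilyl)acetylide 3 (not isolated)
Conditions: n-BuLi, THF, −78 °C; then 2, −78 °C; H2O
Reagents that add atoms: none
Why: 1,2-addition of a lithium acetylide to an aldehyde at low temperature; the carbinol centre is made racemic on purpose, since it is erased in step 2 and set in step 3.

Step 2
Reactants: 4 rac-1-(tert-butyldiphenylsilyloxy)-4-(trimethylsilyl)but-3-yn-2-ol
Product: 5 1-(tert-butyldiphenylsilyloxy)-4-(trimethylsilyl)but-3-yn-2-one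
Conditions: Dess–Martin periodinane, CH2Cl2, 0 °C → rt
Reagents that add atoms: none
Why: Dess–Martin oxidation converts the propargylic alcohol into the ynone under near-neutral conditions that leave both silyl groups in place.

Step 3
Reactants: 5 1-(tert-butyldiphenylsilyloxy)-4-(trimethylsilyl)but-3-yn-2-one
Product: 6 (R)-1-(tert-butyldiphenylsilyloxy)-4-(trimethylsilyl)but-3-yn-2-ol
Conditions: Ru[(S,S)-TsNCHPhCHPhNH](p-cymene) (cat.), i-PrOH, rt
Reagents that add atoms: none
Why: Noyori asymmetric transfer hydrogenation of an α,β-acetylenic ketone; with the alkynyl group in the place of the aryl group the (S,S) complex should deliver hydride to the face that gives the R carbinol (R here because CH2OSi outranks the alkynyl carbon).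

Step 4
Reactants: 6 (R)-1-(tert-butyldiphenylsilyloxy)-4-(trimethylsilyl)but-3-yn-2-ol
Product: 7 (R)-1-(tert-butyldiphenylsilyloxy)but-3-yn-2-ol
Conditions: K2CO3 (cat.), MeOH, 0 °C → rt
Reagents that add atoms: none
Why: base-catalysed methanolysis of the C(sp)–Si bond (protiodesilylation) is much faster than attack on the hindered TBDPS ether, and the carbinol centre is not involved.

Step 5
Reactants: 7 (R)-1-(tert-butyldiphenylsilyloxy)but-3-yn-2-ol
Product: 8 (R)-1-(tert-butyldiphenylsilyloxy)but-3-yn-2-yl methanesulfonate
Conditions: MsCl, Et3N, CH2Cl2, −78 → 0 °C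
Reagents that add atoms: methanesulfonyl chloride, CS(=O)(=O)Cl
Why: mesylation takes place at oxygen, so the configuration at carbon is retained and the leaving group for the SN2' step is in place.

Step 6
Reactants: 8 (R)-1-(tert-butyldiphenylsilyloxy)but-3-yn-2-yl methanesulfonate
Product: 9 (M)-tributyl[4-(tert-butyldiphenylsilyloxy)buta-1,2-dien-1-yl]stannane (axis aR)
Conditions: Bu3SnH, LiN(i-Pr)2, THF, 0 °C; CuBr·SMe2, −78 °C; then 8, −78 °C
Reagents that add atoms: tributylstannyllithium, [Li][Sn](CCCC)(CCCC)CCCC (made from tributyltin hydride, CCCC[SnH](CCCC)CCCC)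
Why: anti SN2' displacement of a propargylic mesylate by a stannylcuprate; tin enters at the alkyne terminus on the face opposite to the departing mesylate, so the R centre is converted into the M allene axis.

Step 7
Reactants: 10 ω-pentadecalactone
Product: 11 15-hydroxy-N-methoxy-N-methylpentadecanamide
Conditions: MeNH(OMe)·HCl, i-PrMgCl, THF, −20 → 0 °C; aq NH4Cl
Reagents that add atoms: N,O-dimethylhydroxylamine hydrochloride, CNOC.Cl
Why: aminolysis of the lactone by the magnesium amide of N,O-dimethylhydroxylamine (Weinreb amide formation); the strain-free macrolactone reacts like an open-chain ester and does not re-close.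

Step 8
Reactants: 11 15-hydroxy-N-methoxy-N-methylpentadecanamide
Product: 13 16-hydroxyhexadecan-2-one, via bromomagnesium hemiaminal chelate 12 (not isolated)
Conditions: MeMgBr (3 equiv), THF, 0 °C; aq NH4Cl
Reagents that add atoms: methylmagnesium bromide, C[Mg]Br
Why: Weinreb ketone synthesis; the chelated tetrahedral adduct 12 survives until work-up, so only one methyl group is delivered, while one further equivalent of the Grignard reagent is consumed by the hydroxyl.

Step 9
Reactants: 13 16-hydroxyhexadecan-2-one
Product: 14 15-oxohexadecanal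
Conditions: PhI(OAc)2, TEMPO (cat.), CH2Cl2, rt
Reagents that add atoms: none
Why: oxoammonium (TEMPO) oxidation is selective for the primary alcohol, stops at the aldehyde in the absence of water and leaves the ketone untouched.

Step 10
Reactants: 14 15-oxohexadecanal; 9 (M)-tributyl[4-(tert-butyldiphenylsilyloxy)buta-1,2-dien-1-yl]stannane
Product: 15 (3R,4S)-3-[(tert-butyldiphenylsilyloxy)methyl]-4-hydroxynonadec-1-yn-18-one
Conditions: BF3·OEt2 (2 equiv), CH2Cl2, −78 °C; aq NaHCO3, then KF
Reagents that add atoms: none
Why: Lewis-acid-promoted SE2' addition of an allenylstannane to an aldehyde through an open transition state: the BF3-bound aldehyde is attacked by the CH(CH2OSi) terminus on the face anti to the C–Sn bond, which turns the M axis into the 3R centre, the antiperiplanar arrangement that keeps the aldehyde chain away from the allene terminus and its bulky CH2OTBDPS group sets 4S (syn), and at −78 °C the aldehyde is far more electrophilic than the methyl ketone.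

Step 11
Reactants: 15 (3R,4S)-3-[(tert-butyldiphenylsilyloxy)methyl]-4-hydroxynonadec-1-yn-18-one; 16 carbon monoxide
Product: 17 (4R,5S)-4-[(tert-butyldiphenylsilyloxy)methyl]-3-methylene-5-(14-oxopentadecyl)dihydrofuran-2(3H)-one
Conditions: PdCl2 (cat.), SnCl2 (cat.), PPh3, CO (7 atm), MeCN, 75 °C
Reagents that add atoms: carbon monoxide (16), [C-]#[O+]
Why: Divalent palladium, as the PdCl(SnCl3)(PPh3)2 species formed from PdCl2, SnCl2 and PPh3, binds CO and is attacked by the C4 hydroxyl of 15 to give an alkoxycarbonylpalladium species; the tethered alkyne inserts syn into the Pd–C(=O)O bond, and the exocyclic vinylpalladium is protonated by the HCl released in the first stage, which frees the lactone and returns divalent palladium. The closest known reaction type is the palladium-catalysed cyclocarbonylation of 3-butyn-1-ols to α-methylene-γ-butyrolactones, which accepts secondary alcohols and a substituent on the propargylic carbon. The one ring, the five-membered lactone, closes in the 5-exo-dig mode: the carbonyl carbon bonds to the internal alkyne carbon (O1–C2 and C2–C3 formed) and the terminal carbon becomes the exo-methylene. No stereocentre is created; the two centres set in step 10 lie outside the reacting atoms and are only renumbered (3R,4S to 4R,5S). The step needs exo over endo insertion, which the two-atom tether between carbinol carbon and alkyne enforces, and it needs the secondary hydroxyl to be the only nucleophile, which the TBDPS ether on the primary oxygen secures. Because C3 is never an enolate and the medium is neutral, the C4–H next to the new double bond should neither epimerise nor allow the double bond to move into the ring.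

Step 12
Reactants: 17 (4R,5S)-4-[(tert-butyldiphenylsilyloxy)methyl]-3-methylene-5-(14-oxopentadecyl)dihydrofuran-2(3H)-one
Product: 18 (4R,5S)-4-(hydroxymethyl)-3-methylene-5-(14-oxopentadecyl)dihydrofuran-2(3H)-one
Conditions: HF·pyridine, pyridine, THF, 0 °C → rt
Reagents that add atoms: none
Why: fluoride cleavage of the silyl ether with buffered HF·pyridine avoids a free alkoxide, which could attack the lactone carbonyl or the exo-methylene acceptor; no stereocentre is touched.

Step 13
Reactants: 18 (4R,5S)-4-(hydroxymethyl)-3-methylene-5-(14-oxopentadecyl)dihydrofuran-2(3H)-one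
Product: 20 allo-pertusaric acid, (2S,3S)-4-methylene-5-oxo-2-(14-oxopentadecyl)tetrahydrofuran-3-carboxylic acid, via formyl lactone 19 (not isolated)
Conditions: CrO3, H2SO4, H2O, acetone, 0 °C
Reagents that add atoms: water, O (the second carboxyl oxygen enters through the aldehyde hydrate, which CrO3 oxidises)
Why: Jones oxidation takes the primary alcohol through aldehyde 19 and its hydrate to the acid in acidic medium, where the transient aldehyde is not enolised at C4 and the ketone and α-methylene lactone are inert; the 2S,3S descriptors result from renumbering and changed CIP priorities, not from any change at the centres.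

**Compound list**

1 | ethynyltrimethylsilane | C#C[Si](C)(C)C | starting material
2 | (tert-butyldiphenylsilyloxy)acetaldehyde | CC(C)(C)[Si](OCC=O)(c1ccccc1)c1ccccc1 | starting material
3 | lithium (trimethylsilyl)acetylide | [Li]C#C[Si](C)(C)C | intermediate (not isolated)
4 | rac-1-(tert-butyldiphenylsilyloxy)-4-(trimethylsilyl)but-3-yn-2-ol | OC(C#C[Si](C)(C)C)CO[Si](c1ccccc1)(c1ccccc1)C(C)(C)C | intermediate
5 | 1-(tert-butyldiphenylsilyloxy)-4-(trimethylsilyl)but-3-yn-2-one | O=C(C#C[Si](C)(C)C)CO[Si](c1ccccc1)(c1ccccc1)C(C)(C)C | intermediate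
6 | (R)-1-(tert-butyldiphenylsilyloxy)-4-(trimethylsilyl)but-3-yn-2-ol | O[C@H](C#C[Si](C)(C)C)CO[Si](c1ccccc1)(c1ccccc1)C(C)(C)C | intermediate
7 | (R)-1-(tert-butyldiphenylsilyloxy)but-3-yn-2-ol | O[C@H](C#C)CO[Si](c1ccccc1)(c1ccccc1)C(C)(C)C | intermediate
8 | (R)-1-(tert-butyldiphenylsilyloxy)but-3-yn-2-yl methanesulfonate | CS(=O)(=O)O[C@H](C#C)CO[Si](c1ccccc1)(c1ccccc1)C(C)(C)C | intermediate
9 | (M)-tributyl[4-(tert-butyldiphenylsilyloxy)buta-1,2-dien-1-yl]stannane (axis aR) | [H]C([Sn](CCCC)(CCCC)CCCC)=[C@@]=C([H])CO[Si](c1ccccc1)(c1ccccc1)C(C)(C)C | intermediate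
10 | ω-pentadecalactone | O=C1CCCCCCCCCCCCCCO1 | starting material
11 | 15-hydroxy-N-methoxy-N-methylpentadecanamide | CON(C)C(=O)CCCCCCCCCCCCCCO | intermediate
12 | bis(bromomagnesium) salt of 2-[methoxy(methyl)amino]hexadecane-2,16-diol (hemiaminal chelate) | CON(C)C(C)(O[Mg]Br)CCCCCCCCCCCCCCO[Mg]Br | intermediate (not isolated)
13 | 16-hydroxyhexadecan-2-one | CC(=O)CCCCCCCCCCCCCCO | intermediate
14 | 15-oxohexadecanal | CC(=O)CCCCCCCCCCCCCC=O | intermediate
15 | (3R,4S)-3-[(tert-butyldiphenylsilyloxy)methyl]-4-hydroxynonadec-1-yn-18-one | O[C@@H](CCCCCCCCCCCCCC(C)=O)[C@H](C#C)CO[Si](c1ccccc1)(c1ccccc1)C(C)(C)C | intermediate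
16 | carbon monoxide | [C-]#[O+] | starting material
17 | (4R,5S)-4-[(tert-butyldiphenylsilyloxy)methyl]-3-methylene-5-(14-oxopentadecyl)dihydrofuran-2(3H)-one | C=C1C(=O)O[C@@H](CCCCCCCCCCCCCC(C)=O)[C@H]1CO[Si](c2ccccc2)(c3ccccc3)C(C)(C)C | intermediate
18 | (4R,5S)-4-(hydroxymethyl)-3-methylene-5-(14-oxopentadecyl)dihydrofuran-2(3H)-one | C=C1C(=O)O[C@@H](CCCCCCCCCCCCCC(C)=O)[C@H]1CO | intermediate
19 | (2S,3S)-4-methylene-5-oxo-2-(14-oxopentadecyl)tetrahydrofuran-3-carbaldehyde | C=C1C(=O)O[C@@H](CCCCCCCCCCCCCC(C)=O)[C@H]1C=O | intermediate (not isolated)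
20 | allo-pertusaric acid, (2S,3S)-4-methylene-5-oxo-2-(14-oxopentadecyl)tetrahydrofuran-3-carboxylic acid | C=C1C(=O)O[C@@H](CCCCCCCCCCCCCC(C)=O)[C@H]1C(=O)O | target

**Step count**

Total: 13 steps. Longest linear sequence: 10 steps (steps 1–6, then 10–13); the aldehyde branch contributes steps 7–9.

**Steps most likely to fail**

Step 10. The open transition state may discriminate poorly between syn and anti approach when the aldehyde is unbranched, so simple diastereoselection at C4 may be low. The stannane may also lose its silyloxy group by 1,4-elimination under BF3. The fallback sets out from ynone 5 and aldehyde 14 and comes back at 15. Ynone 5 is reduced with Ru[(R,R)-TsNCHPhCHPhNH](p-cymene) in i-PrOH to (S)-1-(tert-butyldiphenylsilyloxy)-4-(trimethylsilyl)but-3-yn-2-ol F1. K2CO3/MeOH gives (S)-1-(tert-butyldiphenylsilyloxy)but-3-yn-2-ol F2, and MsCl/Et3N gives (S)-1-(tert-butyldiphenylsilyloxy)but-3-yn-2-yl methanesulfonate F3. F3 and 14 are then combined with PdCl2(dppf) (cat.) and InI in THF–HMPA at rt. Zerovalent palladium formed in the flask displaces the mesylate anti, the allenyl group passes to indium, and addition occurs through a closed six-membered transition state. This mode is anti-selective with linear aldehydes and should give (3R,4R)-3-[(tert-butyldiphenylsilyloxy)methyl]-4-hydroxynonadec-1-yn-18-one F4. The enantiomeric mesylate is needed because the closed transition state delivers the aldehyde syn to the metal, so C3 ends up 3R as in 15. Mitsunobu inversion at C4 (4-nitrobenzoic acid, PPh3, DIAD, toluene) should give (3R,4S)-3-[(tert-butyldiphenylsilyloxy)methyl]-18-oxononadec-1-yn-4-yl 4-nitrobenzoate F5, and K2CO3/MeOH returns 15.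

Step 11. The catalytic cycle may stall (palladium black, slow alkoxycarbonylation at the hindered secondary hydroxyl), PPh3 may add to the product's acceptor, or the exocyclic double bond may migrate into the ring on prolonged heating. The fallback sets out from 15 and comes back at 17, forming the same two bonds through a vinyl halide. Markovnikov hydroiodination of the terminal alkyne (NaI, TMSCl, H2O, MeCN, rt) should give (3R,4S)-3-[(tert-butyldiphenylsilyloxy)methyl]-4-hydroxy-2-iodononadec-1-en-18-one F6. Carbonylative lactonisation (Pd(PPh3)4 cat., CO 1 atm, K2CO3, THF, 50 °C) then proceeds by oxidative addition of zerovalent palladium into the C–I bond, CO insertion and intramolecular alcoholysis of the acylpalladium, giving 17 under mild, low-pressure conditions.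

Step 12. Once the primary hydroxyl is free it is also γ to the lactone carbonyl, so acyl migration to the isomeric lactone (with the C5 oxygen released as a secondary alcohol) may compete during desilylation or handling; Jones oxidation would then give the wrong product. The fallback sets out from 15 and comes back at 20, and never accumulates the free hydroxymethyl lactone. TBAF (THF, 0 °C) gives (3R,4S)-4-hydroxy-3-(hydroxymethyl)nonadec-1-yn-18-one F7. Selective silylation of the primary hydroxyl (TBSCl, imidazole, CH2Cl2, 0 °C) gives (3R,4S)-3-[(tert-butyldimethylsilyloxy)methyl]-4-hydroxynonadec-1-yn-18-one F8. Cyclocarbonylation as in step 11 gives (4R,5S)-4-[(tert-butyldimethylsilyloxy)methyl]-3-methylene-5-(14-oxopentadecyl)dihydrofuran-2(3H)-one F9. Jones reagent (CrO3, H2SO4, acetone, 0 °C) cleaves the primary TBS ether and oxidises the alcohol as it is released, giving 20 in one operation.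

**Further compounds**

F1 | step 10 | (S)-1-(tert-butyldiphenylsilyloxy)-4-(trimethylsilyl)but-3-yn-2-ol | O[C@@H](C#C[Si](C)(C)C)CO[Si](c1ccccc1)(c1ccccc1)C(C)(C)C
F2 | step 10 | (S)-1-(tert-butyldiphenylsilyloxy)but-3-yn-2-ol | O[C@@H](C#C)CO[Si](c1ccccc1)(c1ccccc1)C(C)(C)C
F3 | step 10 | (S)-1-(tert-butyldiphenylsilyloxy)but-3-yn-2-yl methanesulfonate | CS(=O)(=O)O[C@@H](C#C)CO[Si](c1ccccc1)(c1ccccc1)C(C)(C)C
F4 | step 10 | (3R,4R)-3-[(tert-butyldiphenylsilyloxy)methyl]-4-hydroxynonadec-1-yn-18-one | O[C@H](CCCCCCCCCCCCCC(C)=O)[C@H](C#C)CO[Si](c1ccccc1)(c1ccccc1)C(C)(C)C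
F5 | step 10 | (3R,4S)-3-[(tert-butyldiphenylsilyloxy)methyl]-18-oxononadec-1-yn-4-yl 4-nitrobenzoate | O=C(O[C@@H](CCCCCCCCCCCCCC(C)=O)[C@H](C#C)CO[Si](c1ccccc1)(c1ccccc1)C(C)(C)C)c1ccc(cc1)[N+](=O)[O-]
F6 | step 11 | (3R,4S)-3-[(tert-butyldiphenylsilyloxy)methyl]-4-hydroxy-2-iodononadec-1-en-18-one | O[C@@H](CCCCCCCCCCCCCC(C)=O)[C@H](C(I)=C)CO[Si](c1ccccc1)(c1ccccc1)C(C)(C)C
F7 | step 12 | (3R,4S)-4-hydroxy-3-(hydroxymethyl)nonadec-1-yn-18-one | O[C@@H](CCCCCCCCCCCCCC(C)=O)[C@H](C#C)CO
F8 | step 12 | (3R,4S)-3-[(tert-butyldimethylsilyloxy)methyl]-4-hydroxynonadec-1-yn-18-one | O[C@@H](CCCCCCCCCCCCCC(C)=O)[C@H](C#C)CO[Si](C)(C)C(C)(C)C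
F9 | step 12 | (4R,5S)-4-[(tert-butyldimethylsilyloxy)methyl]-3-methylene-5-(14-oxopentadecyl)dihydrofuran-2(3H)-one | C=C1C(=O)O[C@@H](CCCCCCCCCCCCCC(C)=O)[C@H]1CO[Si](C)(C)C(C)(C)C
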